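**Retrosynthetic overview**

1. Ring letters: A = 4-oxyphenyl on C2 of furan ring 1; B = central benzene; C = 3,5-dioxygenated benzene fused to the seven-membered ring; D = 2,4-dioxyphenyl on the seven-ring CH; E = 3,5-dioxyphenyl on C3 of furan ring 2; F = 2,4-dioxyphenyl on C2 of furan ring 2.
2. The strategy rests on furan ring 2: its O–C2(ring F)–C3(ring E) unit is an intact oxyresveratrol, held to ring B by one C–O bond and by one C–C bond at the ring B carbon next to the seven-ring CH2.
3. Disconnections: eight aryl methyl ethers (last step); furan ring 2 by oxidative (3+2) cross-coupling of a 4-hydroxystilbene with the only free phenol of the seven-ring dimer; the seven-membered ring by acid-mediated Friedel–Crafts hydroarylation of a 2,4-dimethoxystyryl group; furan ring 1 by benzofuran synthesis and hydrogenation.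
4. Absolute configuration enters by resolution of the first chiral intermediate as a menthyl carbonate; C3 of furan ring 1 then controls C2 (acid equilibration to trans) and the seven-ring methine.
5. Ring order: ring B (purchased) → furan ring 1 (aromatic, then cis-dihydro) → seven-membered ring (with C2 epimerisation to trans) → furan ring 2.

Key step: step 12

Remark: compound 9 is racemic and is drawn as the (2S,3R) enantiomer that is carried on after step 5. The seven-ring closure in step 10 is assumed to give the diastereomer in which the ring D aryl group and the hydrogen at C3 of furan ring 1 lie on the same side of the seven-membered ring, which is the arrangement in the target; the acid closure of epsilon-viniferin to ampelopsin B is the analogy for this closure.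

**Route**

Step 1
Reactants: 1 methyl 3-(benzyloxy)-5-hydroxybenzoate; 2 2-bromo-1-(3,5-dimethoxyphenyl)ethan-1-one
Product: 3 methyl 3-(benzyloxy)-5-[2-(3,5-dimethoxyphenyl)-2-oxoethoxy]benzoate
Conditions: K2CO3, acetone, reflux
Reagents that add atoms: none
Why: Williamson ether synthesis, in which the only phenoxide of 1 displaces the reactive alpha-bromide of 2 by SN2 while the ester and the benzyl ether are inert to K2CO3.

Step 2
Reactants: 3 methyl 3-(benzyloxy)-5-[2-(3,5-dimethoxyphenyl)-2-oxoethoxy]benzoate
Product: 5 methyl 6-(benzyloxy)-3-(3,5-dimethoxyphenyl)-1-benzofuran-4-carboxylate, via tertiary carbinol 4 (not isolated)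
Conditions: Bi(OTf)3 (10 mol %), CH2Cl2, reflux
Reagents that add atoms: none
Why: Lewis-acid-catalysed cyclodehydration (intramolecular Friedel–Crafts hydroxyalkylation, then loss of water) at the ring carbon para to the benzyloxy group, which puts the ester at C4 and the masked phenol at C6 of the benzofuran.

Step 3
Reactants: 5 methyl 6-(benzyloxy)-3-(3,5-dimethoxyphenyl)-1-benzofuran-4-carboxylate; 6 4-bromoanisole
Product: 7 methyl 6-(benzyloxy)-3-(3,5-dimethoxyphenyl)-2-(4-methoxyphenyl)-1-benzofuran-4-carboxylate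
Conditions: Pd(OAc)2 (5 mol %), PCy3·HBF4, PivOH (30 mol %), K2CO3, DMA, 100 °C
Reagents that add atoms: none
Why: Palladium-catalysed direct C–H arylation (carboxylate-assisted concerted metalation–deprotonation) at C2, the only furan C–H bond of 5.

Step 4
Reactants: 7 methyl 6-(benzyloxy)-3-(3,5-dimethoxyphenyl)-2-(4-methoxyphenyl)-1-benzofuran-4-carboxylate
Product: 9 methyl cis-3-(3,5-dimethoxyphenyl)-6-hydroxy-2-(4-methoxyphenyl)-2,3-dihydro-1-benzofuran-4-carboxylate (racemic; (2S,3R) form drawn), via debenzylated benzofuranol 8 (not isolated)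
Conditions: H2 (40 bar), Pd(OH)2/C, EtOAc–AcOH, 50 °C
Reagents that add atoms: none
Why: Heterogeneous hydrogenation, in which the benzyl ether is hydrogenolysed first and the furan C2=C3 bond then takes up H2 by syn addition, so the two new stereocentres form cis to one another as a racemate and the phenol needed for resolution is freed.

Step 5
Reactants: 9 methyl cis-3-(3,5-dimethoxyphenyl)-6-hydroxy-2-(4-methoxyphenyl)-2,3-dihydro-1-benzofuran-4-carboxylate (racemic)
Product: 10 methyl (2S,3R)-3-(3,5-dimethoxyphenyl)-2-(4-methoxyphenyl)-6-({[(1R,2S,5R)-menthyl]oxy}carbonyloxy)-2,3-dihydro-1-benzofuran-4-carboxylate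
Conditions: (1R,2S,5R)-menthyl chloroformate, Et3N, DMAP (cat.), CH2Cl2, 0 °C → rt; the two diastereomeric carbonates separated on SiO2 and by crystallisation
Reagents that add atoms: (1R,2S,5R)-menthyl chloroformate, CC(C)[C@@H]1CC[C@@H](C)C[C@H]1OC(Cl)=O
Why: Acylation of the phenol with an enantiopure chloroformate (classical resolution through covalent diastereomers) turns the two enantiomers of 9 into two diastereomeric carbonates, of which 10 would be isolated, the (2R,3S) diastereomer set aside, and the configuration assigned by X-ray analysis against the menthyl centres.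

Step 6
Reactants: 10 methyl (2S,3R)-3-(3,5-dimethoxyphenyl)-2-(4-methoxyphenyl)-6-({[(1R,2S,5R)-menthyl]oxy}carbonyloxy)-2,3-dihydro-1-benzofuran-4-carboxylate
Product: 11 (2S,3R)-3-(3,5-dimethoxyphenyl)-4-(hydroxymethyl)-2-(4-methoxyphenyl)-2,3-dihydro-1-benzofuran-6-ol
Conditions: LiAlH4, THF, 0 °C → rt
Reagents that add atoms: none
Why: Hydride reduction, in which LiAlH4 reduces the methyl ester to the primary alcohol and cleaves the aryl carbonate, so the auxiliary leaves without a separate step and the stereocentres are untouched.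

Step 7
Reactants: 11 (2S,3R)-3-(3,5-dimethoxyphenyl)-4-(hydroxymethyl)-2-(4-methoxyphenyl)-2,3-dihydro-1-benzofuran-6-ol
Product: 12 (2S,3R)-3-(3,5-dimethoxyphenyl)-6-hydroxy-2-(4-methoxyphenyl)-2,3-dihydro-1-benzofuran-4-carbaldehyde
Conditions: activated MnO2, EtOAc, rt
Reagents that add atoms: none
Why: Chemoselective MnO2 oxidation of a benzylic alcohol, which stops at the aldehyde and should leave the phenol and the dihydrofuran alone.

Step 8
Reactants: 13 (2,4-dimethoxyphenyl)methanol
Product: 14 diethyl [(2,4-dimethoxyphenyl)methyl]phosphonate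
Conditions: P(OEt)3, ZnI2, toluene, reflux
Reagents that add atoms: triethyl phosphite, CCOP(OCC)OCC
Why: ZnI2-mediated Michaelis–Arbuzov-type phosphonylation, in which the electron-rich benzylic alcohol ionises, is captured by the phosphite and the phosphonium intermediate is dealkylated to the phosphonate.

Step 9
Reactants: 12 (2S,3R)-3-(3,5-dimethoxyphenyl)-6-hydroxy-2-(4-methoxyphenyl)-2,3-dihydro-1-benzofuran-4-carbaldehyde; 14 diethyl [(2,4-dimethoxyphenyl)methyl]phosphonate
Product: 15 (2S,3R)-3-(3,5-dimethoxyphenyl)-4-[(E)-2-(2,4-dimethoxyphenyl)ethenyl]-2-(4-methoxyphenyl)-2,3-dihydro-1-benzofuran-6-ol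
Conditions: KOtBu (3.2 equiv), THF, 0 °C → rt
Reagents that add atoms: none
Why: Horner–Wadsworth–Emmons olefination of a non-enolisable aldehyde giving the (E)-stilbene, with extra base consumed by the phenol, which sits meta to the aldehyde and so does not deactivate it.

Step 10
Reactants: 15 (2S,3R)-3-(3,5-dimethoxyphenyl)-4-[(E)-2-(2,4-dimethoxyphenyl)ethenyl]-2-(4-methoxyphenyl)-2,3-dihydro-1-benzofuran-6-ol
Product: 17 (1R,8R,16R)-8-(2,4-dimethoxyphenyl)-4,6-dimethoxy-16-(4-methoxyphenyl)-15-oxatetracyclo[8.6.1.0^2,7.0^14,17]heptadeca-2(7),3,5,10(17),11,13-hexaen-12-ol (seven-ring dimer; free ring B phenol; trans furan ring 1), via cis-dihydrofuran epimer 16 (not isolated)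
Conditions: TFA, CH2Cl2 (dilute), 0 °C → rt
Reagents that add atoms: none
Why: Brønsted-acid-mediated intramolecular Friedel–Crafts hydroarylation with C2 epimerisation, in which protonation of the styrene at the carbon on ring B gives a 2,4-dimethoxybenzyl cation that the ortho carbon of ring C traps, the ring D aryl group taking the side of the C3 hydrogen under control of C3 of furan ring 1, and reversible ionisation of the benzylic C2–O bond then turns the cis-dihydrofuran into the more stable trans isomer.

Step 11
Reactants: 18 4-hydroxy-2-methoxybenzaldehyde; 19 diethyl [(3,5-dimethoxyphenyl)methyl]phosphonate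
Product: 20 4-[(E)-2-(3,5-dimethoxyphenyl)ethenyl]-3-methoxyphenol
Conditions: KOtBu (3 equiv), DMF, 0 °C → 50 °C
Reagents that add atoms: none
Why: Horner–Wadsworth–Emmons olefination run on the unprotected hydroxy aldehyde with excess base, giving the (E)-4-hydroxystilbene directly.

Step 12
Reactants: 17 seven-ring dimer with free ring B phenol; 20 4-[(E)-2-(3,5-dimethoxyphenyl)ethenyl]-3-methoxyphenol
Product: 22 ring F phenol octamethyl ether of the target (furan ring 1: 2R,3R; seven-ring CH: R; furan ring 2: 2S,3S), via para-quinone methide 21 (not isolated)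
Conditions: FeCl3·6H2O (4 equiv), acetone–CH2Cl2, 0 °C → rt, 20 (2 equiv) added over 6 h by syringe pump
Reagents that add atoms: none
Why: FeCl3 oxidises the phenols by one electron each; the phenoxyl radical of 20 carries spin at the stilbene carbon bearing ring E, and this carbon bonds to the ring B carbon of 17 that is ortho to the free hydroxyl, para to the furan-1 oxygen and next to the seven-ring CH2, after which tautomerisation rearomatises ring B and leaves para-quinone methide 21. The ring B hydroxyl then adds to the methide carbon in a 5-exo-trig oxa-Michael closure, which forms furan ring 2 and restores ring F as a phenol. The closest known reaction type is the biomimetic oxidative coupling of 4-hydroxystilbenes with resorcinol-type phenols to trans-2,3-diaryl-2,3-dihydrobenzofurans, the coupling mode that leads from resveratrol to epsilon-viniferin and on to its trimers. C3 of furan ring 2 is fixed in the C–C bond-forming event, where only the existing stereocentres of 17 (ring C on one face of ring B and the seven-ring CH2 beside the reacting carbon) can bias it, so no strong preference is assumed and the two 2,3-trans diastereomers would be separated by chromatography, the one with rings C and E on the same face of ring B being carried on; C2 is set by the reversible oxa-Michael closure, which settles on the 2,3-trans arrangement. Cross-coupling over homodimerisation of 20 is sought by keeping free 20 dilute through slow addition, and regioselectivity rests on the higher reactivity of the ring B carbon that is ortho to one oxygen and para to the other over the carbon between the two oxygens, as in the resorcinol ring of resveratrol.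

Step 13
Reactants: 22 ring F phenol octamethyl ether of the target
Product: 23 CNP0283541.1 (nonaphenol; furan ring 1: 2R,3R; seven-ring CH: R; furan ring 2: 2S,3S)
Conditions: BBr3 (excess), CH2Cl2, −78 °C → rt; then ice-water
Reagents that add atoms: none
Why: Lewis-acid ether cleavage, in which BBr3 coordinates each methoxy oxygen and bromide removes the methyl group by SN2, so no bond to a stereocentre is broken in the intended pathway and a transient opening of a benzylic C2–O bond can re-close to the more stable trans-dihydrofuran.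

**Compound list**

1 | methyl 3-(benzyloxy)-5-hydroxybenzoate | COC(=O)c1cc(O)cc(OCc2ccccc2)c1 | starting material
2 | 2-bromo-1-(3,5-dimethoxyphenyl)ethan-1-one | COc1cc(cc(OC)c1)C(=O)CBr | starting material
3 | methyl 3-(benzyloxy)-5-[2-(3,5-dimethoxyphenyl)-2-oxoethoxy]benzoate | COC(=O)c1cc(OCc2ccccc2)cc(OCC(=O)c2cc(OC)cc(OC)c2)c1 | intermediate
4 | methyl 6-(benzyloxy)-3-(3,5-dimethoxyphenyl)-3-hydroxy-2,3-dihydro-1-benzofuran-4-carboxylate (racemic carbinol) | COC(=O)c1cc(OCc2ccccc2)cc2OCC(O)(c3cc(OC)cc(OC)c3)c12 | intermediate (not isolated)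
5 | methyl 6-(benzyloxy)-3-(3,5-dimethoxyphenyl)-1-benzofuran-4-carboxylate | COC(=O)c1cc(OCc2ccccc2)cc2occ(-c3cc(OC)cc(OC)c3)c12 | intermediate
6 | 4-bromoanisole | COc1ccc(Br)cc1 | starting material
7 | methyl 6-(benzyloxy)-3-(3,5-dimethoxyphenyl)-2-(4-methoxyphenyl)-1-benzofuran-4-carboxylate | COC(=O)c1cc(OCc2ccccc2)cc2oc(-c3ccc(OC)cc3)c(-c3cc(OC)cc(OC)c3)c12 | intermediate
8 | methyl 3-(3,5-dimethoxyphenyl)-6-hydroxy-2-(4-methoxyphenyl)-1-benzofuran-4-carboxylate | COC(=O)c1cc(O)cc2oc(-c3ccc(OC)cc3)c(-c3cc(OC)cc(OC)c3)c12 | intermediate (not isolated)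
9 | methyl cis-3-(3,5-dimethoxyphenyl)-6-hydroxy-2-(4-methoxyphenyl)-2,3-dihydro-1-benzofuran-4-carboxylate, racemic, (2S,3R) enantiomer drawn | COc1ccc([C@H]2Oc3cc(O)cc(C(=O)OC)c3[C@H]2c2cc(OC)cc(OC)c2)cc1 | intermediate
10 | methyl (2S,3R)-3-(3,5-dimethoxyphenyl)-2-(4-methoxyphenyl)-6-({[(1R,2S,5R)-menthyl]oxy}carbonyloxy)-2,3-dihydro-1-benzofuran-4-carboxylate | COc1ccc([C@H]2Oc3cc(OC(=O)O[C@@H]4C[C@H](C)CC[C@H]4C(C)C)cc(C(=O)OC)c3[C@H]2c2cc(OC)cc(OC)c2)cc1 | intermediate
11 | (2S,3R)-3-(3,5-dimethoxyphenyl)-4-(hydroxymethyl)-2-(4-methoxyphenyl)-2,3-dihydro-1-benzofuran-6-ol | COc1ccc([C@H]2Oc3cc(O)cc(CO)c3[C@H]2c2cc(OC)cc(OC)c2)cc1 | intermediate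
12 | (2S,3R)-3-(3,5-dimethoxyphenyl)-6-hydroxy-2-(4-methoxyphenyl)-2,3-dihydro-1-benzofuran-4-carbaldehyde | COc1ccc([C@H]2Oc3cc(O)cc(C=O)c3[C@H]2c2cc(OC)cc(OC)c2)cc1 | intermediate
13 | (2,4-dimethoxyphenyl)methanol | COc1ccc(CO)c(OC)c1 | starting material
14 | diethyl [(2,4-dimethoxyphenyl)methyl]phosphonate | CCOP(=O)(Cc1ccc(OC)cc1OC)OCC | intermediate
15 | (2S,3R)-3-(3,5-dimethoxyphenyl)-4-[(E)-2-(2,4-dimethoxyphenyl)ethenyl]-2-(4-methoxyphenyl)-2,3-dihydro-1-benzofuran-6-ol | COc1ccc([C@H]2Oc3cc(O)cc(/C=C/c4ccc(OC)cc4OC)c3[C@H]2c2cc(OC)cc(OC)c2)cc1 | intermediate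
16 | (1R,8R,16S)-8-(2,4-dimethoxyphenyl)-4,6-dimethoxy-16-(4-methoxyphenyl)-15-oxatetracyclo[8.6.1.0^2,7.0^14,17]heptadeca-2(7),3,5,10(17),11,13-hexaen-12-ol (cis-dihydrofuran epimer of 17) | COc1ccc([C@H]2Oc3cc(O)cc4c3[C@H]2c2cc(OC)cc(OC)c2[C@@H](c2ccc(OC)cc2OC)C4)cc1 | intermediate (not isolated)
17 | (1R,8R,16R)-8-(2,4-dimethoxyphenyl)-4,6-dimethoxy-16-(4-methoxyphenyl)-15-oxatetracyclo[8.6.1.0^2,7.0^14,17]heptadeca-2(7),3,5,10(17),11,13-hexaen-12-ol (seven-ring dimer, free ring B phenol, trans furan ring 1) | COc1ccc([C@@H]2Oc3cc(O)cc4c3[C@H]2c2cc(OC)cc(OC)c2[C@@H](c2ccc(OC)cc2OC)C4)cc1 | intermediate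
18 | 4-hydroxy-2-methoxybenzaldehyde | COc1cc(O)ccc1C=O | starting material
19 | diethyl [(3,5-dimethoxyphenyl)methyl]phosphonate | CCOP(=O)(Cc1cc(OC)cc(OC)c1)OCC | starting material
20 | 4-[(E)-2-(3,5-dimethoxyphenyl)ethenyl]-3-methoxyphenol | COc1cc(/C=C/c2ccc(O)cc2OC)cc(OC)c1 | intermediate
21 | para-quinone methide: 17 carrying on the ring B carbon next to the CH2 a CH(ring E) group bonded to the exocyclic methide carbon of a 2-methoxy-4-oxocyclohexa-2,5-dien-1-ylidene | COc1ccc([C@@H]2Oc3cc(O)c(c4c3[C@H]2c2cc(OC)cc(OC)c2[C@@H](c2ccc(OC)cc2OC)C4)[C@H](c2cc(OC)cc(OC)c2)C=C2C=CC(=O)C=C2OC)cc1 | intermediate (not isolated)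
22 | octamethyl ether of the target with the 4-hydroxyl of ring F free; furan ring 1 (2R,3R) trans, seven-ring CH (R), furan ring 2 (2S,3S) trans | COc1ccc([C@@H]2Oc3cc4c(c5c3[C@H]2c2cc(OC)cc(OC)c2[C@@H](c2ccc(OC)cc2OC)C5)[C@H](c2cc(OC)cc(OC)c2)[C@@H](c2ccc(O)cc2OC)O4)cc1 | intermediate
23 | CNP0283541.1; furan ring 1 (2R,3R) trans, seven-ring CH (R), furan ring 2 (2S,3S) trans | Oc1ccc([C@@H]2Oc3cc4c(c5c3[C@H]2c2cc(O)cc(O)c2[C@@H](c2ccc(O)cc2O)C5)[C@H](c2cc(O)cc(O)c2)[C@@H](c2ccc(O)cc2O)O4)cc1 | target

**Step count**

Total: 13 steps. Longest linear sequence: 11 steps (1–7, 9, 10, 12, 13).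

**Steps most likely to fail**

1. Step 12. Homodimerisation of the stilbene radical may outrun cross-coupling, bond formation may occur at the ring B carbon between the two oxygens, facial discrimination at C3 of furan ring 2 may be low, and the product may be oxidised further. Fallback: setting out from 17, furan ring 2 would be built by the sequence used for furan ring 1. O-Alkylation of 17 with 2 (K2CO3, acetone) would give the aryloxy ketone F1. Bi(OTf)3-catalysed cyclodehydration onto the ring B carbon para to the furan-1 oxygen would give the 3-aryl benzofuran F2. Pd(OAc)2-catalysed C2 arylation with 1-bromo-2,4-dimethoxybenzene would give the 2,3-diaryl benzofuran F3. Hydrogenation over Pd(OH)2/C from the face away from ring C would give the cis-dihydrofuran F4, in which ring E lies on the ring C face, and TFA-mediated epimerisation at C2 would give the nonamethyl ether F5. BBr3 demethylation of F5 rejoins the route at 23.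

2. Step 13. BBr3 may ionise the benzylic C2–O bond of furan ring 2, whose cation is stabilised by the 2,4-dioxygenated ring F, leading to ring opening and cationic rearrangement, and cleavage of eight ethers may stall. Fallback: setting out from 17, BBr3 (CH2Cl2, −78 °C → rt) would remove the five methyl groups while only the less labile furan ring 1 is present, giving the free hexaphenol dimer F6. Oxidative cross-coupling of F6 with commercial oxyresveratrol (FeCl3·6H2O, acetone–water), run as in step 12 but on unprotected material and therefore with lower chemoselectivity, would close furan ring 2 and rejoin the route at 23, so that no ether cleavage follows formation of the acid-sensitive ring.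

3. Step 5. The two menthyl carbonates may not differ enough in chromatographic or crystallisation behaviour, because the menthyl group is remote from the stereocentres. Fallback: setting out from 9, direct enantiomer separation by preparative HPLC on a chiral stationary phase (amylose tris(3,5-dimethylphenylcarbamate)) would give the (2S,3R) enantiomer F7, and LiAlH4 reduction of F7 rejoins the route at 11.

**Further compounds**

F1 | step 12 | aryloxy ketone: 17 with its ring B oxygen alkylated by CH2C(=O)(3,5-dimethoxyphenyl) | COc1ccc([C@@H]2Oc3cc(OCC(=O)c5cc(OC)cc(OC)c5)cc4c3[C@H]2c2cc(OC)cc(OC)c2[C@@H](c2ccc(OC)cc2OC)C4)cc1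
F2 | step 12 | 3-aryl benzofuran: furan ring 2 aromatic, ring E at C3, C2 unsubstituted | COc1ccc([C@@H]2Oc3cc4c(c5c3[C@H]2c2cc(OC)cc(OC)c2[C@@H](c2ccc(OC)cc2OC)C5)c(-c2cc(OC)cc(OC)c2)co4)cc1
F3 | step 12 | 2,3-diaryl benzofuran: furan ring 2 aromatic, ring E at C3, 2,4-dimethoxyphenyl at C2 | COc1ccc([C@@H]2Oc3cc4c(c5c3[C@H]2c2cc(OC)cc(OC)c2[C@@H](c2ccc(OC)cc2OC)C5)c(-c2cc(OC)cc(OC)c2)c(-c2ccc(OC)cc2OC)o4)cc1
F4 | step 12 | nonamethyl ether with cis furan ring 2 (C2 epimer of F5) | COc1ccc([C@@H]2Oc3cc4c(c5c3[C@H]2c2cc(OC)cc(OC)c2[C@@H](c2ccc(OC)cc2OC)C5)[C@H](c2cc(OC)cc(OC)c2)[C@H](c2ccc(OC)cc2OC)O4)cc1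
F5 | step 12 | nonamethyl ether of the target | COc1ccc([C@@H]2Oc3cc4c(c5c3[C@H]2c2cc(OC)cc(OC)c2[C@@H](c2ccc(OC)cc2OC)C5)[C@H](c2cc(OC)cc(OC)c2)[C@@H](c2ccc(OC)cc2OC)O4)cc1
F6 | step 13 | free hexaphenol seven-ring dimer (all five methyl ethers of 17 cleaved) | Oc1ccc([C@@H]2Oc3cc(O)cc4c3[C@H]2c2cc(O)cc(O)c2[C@@H](c2ccc(O)cc2O)C4)cc1
F7 | step 5 | methyl (2S,3R)-3-(3,5-dimethoxyphenyl)-6-hydroxy-2-(4-methoxyphenyl)-2,3-dihydro-1-benzofuran-4-carboxylate, single enantiomer of 9 | COc1ccc([C@H]2Oc3cc(O)cc(C(=O)OC)c3[C@H]2c2cc(OC)cc(OC)c2)cc1
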